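**Strategy**

The plan rests on disconnecting the C8 prenyl group of ring A and the C6' prenyl group of ring B to prenyl ethers on O5 and O3'. C8 is para to O5 and C6' is para to O3', while the ortho carbons are either substituted (C4a, C2', C4') or, in the case of C6, only a way station, so two Claisen-Cope sequences run in one flask should move both prenyl units from oxygen to carbon without closing a ring. The precursor is a quercetin carrying MOM groups on O3, O7 and O4', prenyl ethers on O5 and O3', and the third prenyl group already on C2'; its O5 ether is built in at the acetophenone stage.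

Key step: step 10

**Remarks on the design**

- Abbreviations: prenyl = 3-methylbut-2-en-1-yl; MOM = methoxymethyl; Eu(fod)3 = tris(6,6,7,7,8,8,8-heptafluoro-2,2-dimethyloctane-3,5-dionato)europium.
- In ring B the Stille C-prenylation is run before the O-prenylation, so that zerovalent palladium never meets an aryl prenyl ether.
- The O5 prenyl ether is placed on the acetophenone. After ring C formation only O3 is free, and a single MOM capping gives the precursor.
- Ring C closure and C3 oxygenation are combined in one alkaline peroxide step, because a nucleophilic oxidant leaves the prenyl alkenes alone.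
- Assumption: the target has no stereocentre and the C2-C1' axis is taken to rotate freely at room temperature; the sp3 centres of 12, 15 and 17 are transient and racemic.

**Route**

Step 1
Reactants: 1 2-bromo-3-hydroxy-4-methoxybenzaldehyde (2-bromoisovanillin, a catalogue compound)
Product: 2 2-bromo-3,4-dihydroxybenzaldehyde
Conditions: BBr3, CH2Cl2, -78 °C to rt; then H2O
Reagents that add atoms: none
Why: Lewis acid demethylation of an aryl methyl ether (boron complexation, then SN2 attack of bromide on the methyl group), to which the aryl bromide and the aldehyde are inert.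

Step 2
Reactants: 2 2-bromo-3,4-dihydroxybenzaldehyde
Product: 3 2-bromo-3-hydroxy-4-(methoxymethoxy)benzaldehyde
Conditions: MOMCl (1.05 equiv), K2CO3 (1.1 equiv), acetone, 0 °C to rt
Reagents that add atoms: chloromethyl methyl ether, COCCl
Why: Williamson-type MOM protection in which the O4 hydroxyl, para to the formyl group and not flanked by bromine, is the more acidic and less hindered one, so one equivalent of mild base should cap O4 alone.

Step 3
Reactants: 3 2-bromo-3-hydroxy-4-(methoxymethoxy)benzaldehyde; 4 tributyl(3-methylbut-2-en-1-yl)stannane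
Product: 5 3-hydroxy-4-(methoxymethoxy)-2-prenylbenzaldehyde
Conditions: Pd(PPh3)4 (5 mol %), DMF, 100 °C
Reagents that add atoms: tributyl(3-methylbut-2-en-1-yl)stannane (4), CCCC[Sn](CCCC)(CCCC)CC=C(C)C
Why: Stille cross-coupling (oxidative addition of zerovalent palladium into the C-Br bond activated by the ortho formyl group, transmetalation from tin, reductive elimination to the linear prenyl arene), which tolerates the free phenol and the aldehyde.

Step 4
Reactants: 5 3-hydroxy-4-(methoxymethoxy)-2-prenylbenzaldehyde; 6 prenyl bromide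
Product: 7 4-(methoxymethoxy)-2-prenyl-3-(prenyloxy)benzaldehyde
Conditions: K2CO3, DMF, rt
Reagents that add atoms: prenyl bromide (6), CC(C)=CCBr
Why: Williamson ether synthesis (SN2 at the primary allylic bromide) on the only free phenol.

Step 5
Reactants: 8 2,4,6-trihydroxyacetophenone
Product: 9 1-[2,6-dihydroxy-4-(methoxymethoxy)phenyl]ethanone
Conditions: MOMCl (1.0 equiv), K2CO3 (1.0 equiv), acetone, 0 °C
Reagents that add atoms: chloromethyl methyl ether, COCCl
Why: Williamson-type MOM protection in which the O4 hydroxyl, the only one not hydrogen-bonded to the acetyl group, should react first with one equivalent of reagent.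

Step 6
Reactants: 9 1-[2,6-dihydroxy-4-(methoxymethoxy)phenyl]ethanone; 6 prenyl bromide
Product: 10 1-[2-hydroxy-4-(methoxymethoxy)-6-(prenyloxy)phenyl]ethanone
Conditions: K2CO3, acetone, reflux
Reagents that add atoms: prenyl bromide (6), CC(C)=CCBr
Why: Williamson ether synthesis on one of two equivalent hydroxyls, after which the remaining one is locked in a hydrogen bond to the carbonyl and should not react further, while K2CO3 in acetone favours O- over C-alkylation.

Step 7
Reactants: 10 1-[2-hydroxy-4-(methoxymethoxy)-6-(prenyloxy)phenyl]ethanone; 7 4-(methoxymethoxy)-2-prenyl-3-(prenyloxy)benzaldehyde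
Product: 11 (E)-1-[2-hydroxy-4-(methoxymethoxy)-6-(prenyloxy)phenyl]-3-[4-(methoxymethoxy)-2-prenyl-3-(prenyloxy)phenyl]prop-2-en-1-one
Conditions: KOH, EtOH/H2O, rt
Reagents that add atoms: none
Why: Claisen-Schmidt condensation (crossed aldol, then E1cB dehydration) with a non-enolisable aldehyde that has only one ortho substituent, the conjugated E alkene being the thermodynamic product.

Step 8
Reactants: 11 the chalcone of step 7
Product: 13 3-hydroxy-7-(methoxymethoxy)-2-[4-(methoxymethoxy)-2-prenyl-3-(prenyloxy)phenyl]-5-(prenyloxy)chromen-4-one, via trans-dihydroflavonol 12 (not isolated)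
Conditions: H2O2 (30% aq), NaOH, MeOH/THF, 0 °C to rt
Reagents that add atoms: hydrogen peroxide, OO
Why: Algar-Flynn-Oyamada reaction, in which phenoxide conjugate addition and trapping of the enolate by H2O2 give dihydroflavonol 12 and alkaline peroxide dehydrogenates it to the flavonol; the reaction type is established for 4',6'-dialkoxy-2'-hydroxychalcones and the nucleophilic oxidant should not touch the isolated prenyl alkenes.

Step 9
Reactants: 13 the flavonol of step 8
Product: 14 5,3'-di-O-prenyl-2'-C-prenylquercetin 3,7,4'-tri-MOM ether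
Conditions: NaH, DMF, 0 °C; then MOMCl
Reagents that add atoms: chloromethyl methyl ether, COCCl
Why: Williamson-type MOM protection of the only free hydroxyl, the acidic C3 hydroxyl, as its sodium salt.

Step 10
Reactants: 14 5,3'-di-O-prenyl-2'-C-prenylquercetin 3,7,4'-tri-MOM ether
Product: 18 petalostemumol G 3,7,4'-tri-MOM ether, via ring A dienone 15 (not isolated), via 8-prenyl phenol 16 (not isolated), via ring B dienone 17 (not isolated)
Conditions: Eu(fod)3 (20 mol %), NaHCO3, 1,2-dichlorobenzene, 85 °C, then 170 °C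
Reagents that add atoms: none
Why: Trivalent europium held between the C4 carbonyl and O5 should trigger a suprafacial [3,3] Claisen shift of the O5 prenyl group to C6 (dienone 15, now a 1,1-dimethylallyl group), and a [3,3] Cope shift across C6-C7=C8 then hands a normal prenyl group to C8, where loss of the ring proton gives phenol 16. At the higher temperature the O3' ether, which has only the weaker O3'/O4' chelate to offer, should take the same two-stage course through a blocked ortho carbon (drawn as the less crowded C4' in dienone 17; a shift to C2' would lead on to the same carbon) and end at C6', the one ring B carbon from which a proton can be lost. The closest known reactions are the Eu(fod)3-catalysed Claisen-Cope rearrangement of 5-O-prenylflavonols to 8-prenylflavonols and the thermal para-Claisen rearrangement of aryl prenyl ethers with two occupied ortho positions. No ring is closed and no stereocentre is set, the sp3 carbons of 15 and 17 being transient. The step needs para delivery in both rings: in ring B it is enforced because neither quaternary ortho carbon of the dienone can enolise, and in ring A the metal chelate and the steric squeeze on the tertiary allyl group between the C5 oxygen and the O7 MOM ether should make the onward Cope shift faster than enolisation at C6, the more so as the ring A relay is run first at 85 °C, before heat alone could act on it. NaHCO3 keeps the medium non-acidic so that the MOM ethers stay and the freed O3' hydroxyl does not add to the C2' prenyl alkene.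

Step 11
Reactants: 18 petalostemumol G 3,7,4'-tri-MOM ether
Product: 19 petalostemumol G
Conditions: aq. HCl (3 M)/MeOH, 45 °C
Reagents that add atoms: none
Why: Acid-catalysed acetal exchange (MOM cleavage, the CH2OMe unit passing to methanol), for which dilute acid at moderate temperature is the established way to unmask prenylated flavonols without adding the phenols to the neighbouring alkenes.

**Compound list**

1 | 2-bromo-3-hydroxy-4-methoxybenzaldehyde (2-bromoisovanillin) | COc1ccc(C=O)c(Br)c1O | starting material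
2 | 2-bromo-3,4-dihydroxybenzaldehyde | O=Cc1ccc(O)c(O)c1Br | intermediate
3 | 2-bromo-3-hydroxy-4-(methoxymethoxy)benzaldehyde | COCOc1ccc(C=O)c(Br)c1O | intermediate
4 | tributyl(3-methylbut-2-en-1-yl)stannane | CCCC[Sn](CCCC)(CCCC)CC=C(C)C | starting material
5 | 3-hydroxy-4-(methoxymethoxy)-2-(3-methylbut-2-en-1-yl)benzaldehyde | COCOc1ccc(C=O)c(CC=C(C)C)c1O | intermediate
6 | prenyl bromide (1-bromo-3-methylbut-2-ene) | CC(C)=CCBr | starting material
7 | 4-(methoxymethoxy)-2-(3-methylbut-2-en-1-yl)-3-[(3-methylbut-2-en-1-yl)oxy]benzaldehyde | COCOc1ccc(C=O)c(CC=C(C)C)c1OCC=C(C)C | intermediate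
8 | 2,4,6-trihydroxyacetophenone | CC(=O)c1c(O)cc(O)cc1O | starting material
9 | 1-[2,6-dihydroxy-4-(methoxymethoxy)phenyl]ethanone | CC(=O)c1c(O)cc(OCOC)cc1O | intermediate
10 | 1-[2-hydroxy-4-(methoxymethoxy)-6-[(3-methylbut-2-en-1-yl)oxy]phenyl]ethanone | CC(=O)c1c(O)cc(OCOC)cc1OCC=C(C)C | intermediate
11 | (E)-1-[2-hydroxy-4-(methoxymethoxy)-6-(prenyloxy)phenyl]-3-[4-(methoxymethoxy)-2-prenyl-3-(prenyloxy)phenyl]prop-2-en-1-one | COCOc1cc(O)c(C(=O)/C=C/c2ccc(OCOC)c(OCC=C(C)C)c2CC=C(C)C)c(OCC=C(C)C)c1 | intermediate
12 | racemic trans-(2R*,3R*)-3-hydroxy-7-(methoxymethoxy)-2-[4-(methoxymethoxy)-2-prenyl-3-(prenyloxy)phenyl]-5-(prenyloxy)chroman-4-one (one enantiomer drawn) | O[C@@H]1[C@@H](c3ccc(OCOC)c(OCC=C(C)C)c3CC=C(C)C)Oc2cc(OCOC)cc(OCC=C(C)C)c2C1=O | intermediate (not isolated)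
13 | 3-hydroxy-7-(methoxymethoxy)-2-[4-(methoxymethoxy)-2-prenyl-3-(prenyloxy)phenyl]-5-(prenyloxy)chromen-4-one | CC(C)=CCOc1cc(OCOC)cc2oc(c(O)c(=O)c12)-c1ccc(OCOC)c(OCC=C(C)C)c1CC=C(C)C | intermediate
14 | 5,3'-di-O-prenyl-2'-C-prenylquercetin 3,7,4'-tri-MOM ether; 3,7-bis(methoxymethoxy)-2-[4-(methoxymethoxy)-2-prenyl-3-(prenyloxy)phenyl]-5-(prenyloxy)chromen-4-one | CC(C)=CCOc1cc(OCOC)cc2oc(c(OCOC)c(=O)c12)-c1ccc(OCOC)c(OCC=C(C)C)c1CC=C(C)C | intermediate
15 | ring A dienone: 3,7-bis(methoxymethoxy)-6-(2-methylbut-3-en-2-yl)-2-[4-(methoxymethoxy)-2-prenyl-3-(prenyloxy)phenyl]-6H-chromene-4,5-dione, racemic at C6 | C=CC(C)(C)C1C(=O)C2=C(C=C1OCOC)OC(=C(OCOC)C2=O)c1ccc(OCOC)c(OCC=C(C)C)c1CC=C(C)C | intermediate (not isolated)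
16 | 5-hydroxy-3,7-bis(methoxymethoxy)-2-[4-(methoxymethoxy)-2-prenyl-3-(prenyloxy)phenyl]-8-prenylchromen-4-one | CC(C)=CCc1c(OCOC)cc(O)c2c1oc(c(OCOC)c2=O)-c1ccc(OCOC)c(OCC=C(C)C)c1CC=C(C)C | intermediate (not isolated)
17 | ring B dienone: 5-hydroxy-3,7-bis(methoxymethoxy)-2-[4-(methoxymethoxy)-4-(2-methylbut-3-en-2-yl)-3-oxo-2-prenylcyclohexa-1,5-dien-1-yl]-8-prenylchromen-4-one, racemic at C4' | CC(C)=CCc1c(OCOC)cc(O)c2c1oc(c(OCOC)c2=O)C1=C(CC=C(C)C)C(=O)C(OCOC)(C(C)(C)C=C)C=C1 | intermediate (not isolated)
18 | petalostemumol G 3,7,4'-tri-MOM ether; 5-hydroxy-2-[3-hydroxy-4-(methoxymethoxy)-2,6-diprenylphenyl]-3,7-bis(methoxymethoxy)-8-prenylchromen-4-one | CC(C)=CCc1c(OCOC)cc(O)c2c1oc(c(OCOC)c2=O)-c1c(CC=C(C)C)cc(OCOC)c(O)c1CC=C(C)C | intermediate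
19 | petalostemumol G; 2-(3,4-dihydroxy-2,6-diprenylphenyl)-3,5,7-trihydroxy-8-prenylchromen-4-one | CC(C)=CCc1cc(O)c(O)c(CC=C(C)C)c1-c1oc2c(CC=C(C)C)c(O)cc(O)c2c(=O)c1O | target

**Step count and risks**

Total step count: 11. Longest linear sequence: 9 steps (steps 1, 2, 3, 4, 7, 8, 9, 10, 11).

The three steps most likely to fail:

1. Step 10. The ring B ether may stall or lose its prenyl group by C-O cleavage at the temperature it needs, the freed O3' hydroxyl may cyclise onto the C2' prenyl alkene, and ring A may enolise at C6 before the Cope shift. Fallback: the ring B relay is taken out of the flavonol and run on aldehyde 7 as a plain thermal para-Claisen-Cope rearrangement of an aryl prenyl ether with both ortho positions occupied. Heating 7 in N,N-diethylaniline at 190 °C should give 3-hydroxy-4-(methoxymethoxy)-2,6-bis(3-methylbut-2-en-1-yl)benzaldehyde F1. Claisen-Schmidt condensation of F1 with acetophenone 10 (KOH, EtOH) should give (E)-1-[2-hydroxy-4-(methoxymethoxy)-6-(prenyloxy)phenyl]-3-[3-hydroxy-4-(methoxymethoxy)-2,6-diprenylphenyl]prop-2-en-1-one F2. Algar-Flynn-Oyamada oxidation (H2O2, NaOH, MeOH) should give 3-hydroxy-2-[3-hydroxy-4-(methoxymethoxy)-2,6-diprenylphenyl]-7-(methoxymethoxy)-5-(prenyloxy)chromen-4-one F3. Double MOM protection at O3 and O3' (NaH, MOMCl, DMF) should give 3,7-bis(methoxymethoxy)-2-[3,4-bis(methoxymethoxy)-2,6-diprenylphenyl]-5-(prenyloxy)chromen-4-one F4. Ring A alone then undergoes the established europium-catalysed relay (Eu(fod)3, NaHCO3, PhCl, 85 °C) to 5-hydroxy-3,7-bis(methoxymethoxy)-2-[3,4-bis(methoxymethoxy)-2,6-diprenylphenyl]-8-prenylchromen-4-one F5. Aqueous HCl in MeOH removes the four MOM groups, so the fallback rejoins the route at target 19. Its price is a condensation and a ring closure on a ring B with two ortho groups.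

2. Step 8. The phenoxide may attack the alpha carbon instead of the beta carbon, because the 6'-alkoxy group and the ortho prenyl group twist the enone, and this diverts material to the five-membered aurone. Fallback: from chalcone 11, ring C is closed before any oxidant is present. NaOAc in refluxing EtOH should give, by oxa-Michael addition, racemic 7-(methoxymethoxy)-2-[4-(methoxymethoxy)-2-prenyl-3-(prenyloxy)phenyl]-5-(prenyloxy)chroman-4-one F6. I2 in pyridine at 90 °C should dehydrogenate it to 7-(methoxymethoxy)-2-[4-(methoxymethoxy)-2-prenyl-3-(prenyloxy)phenyl]-5-(prenyloxy)chromen-4-one F7. Lithiation at C3 with lithium diisopropylamide (THF, -78 °C), trapping with B(OMe)3 and oxidation of the boronate with NaBO3·4H2O should then give flavonol 13, where the route resumes.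

3. Step 3. The prenyl group may be transferred through its tertiary end (allylic transposition to the 1,1-dimethylallyl isomer), and oxidative addition at a bromide flanked by two ortho groups may be slow. Fallback: from bromide 3, the five-carbon unit is put on in two stages. Stille coupling with allyltributylstannane (Pd(PPh3)4, DMF, 100 °C), whose two allyl termini are equal, should give 3-hydroxy-4-(methoxymethoxy)-2-(prop-2-en-1-yl)benzaldehyde F8. Cross-metathesis with excess 2-methylbut-2-ene (second-generation Grubbs catalyst, CH2Cl2, 40 °C) should turn the allyl group into the prenyl group and return to 5.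

Further compounds
F1 | step 10 | 3-hydroxy-4-(methoxymethoxy)-2,6-bis(3-methylbut-2-en-1-yl)benzaldehyde | O=Cc1c(CC=C(C)C)cc(OCOC)c(O)c1CC=C(C)C
F2 | step 10 | (E)-1-[2-hydroxy-4-(methoxymethoxy)-6-(prenyloxy)phenyl]-3-[3-hydroxy-4-(methoxymethoxy)-2,6-diprenylphenyl]prop-2-en-1-one | O=C(/C=C/c1c(CC=C(C)C)cc(OCOC)c(O)c1CC=C(C)C)c1c(O)cc(OCOC)cc1OCC=C(C)C
F3 | step 10 | 3-hydroxy-2-[3-hydroxy-4-(methoxymethoxy)-2,6-diprenylphenyl]-7-(methoxymethoxy)-5-(prenyloxy)chromen-4-one | CC(C)=CCOc1cc(OCOC)cc2oc(c(O)c(=O)c12)-c1c(CC=C(C)C)cc(OCOC)c(O)c1CC=C(C)C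
F4 | step 10 | 3,7-bis(methoxymethoxy)-2-[3,4-bis(methoxymethoxy)-2,6-diprenylphenyl]-5-(prenyloxy)chromen-4-one | CC(C)=CCOc1cc(OCOC)cc2oc(c(OCOC)c(=O)c12)-c1c(CC=C(C)C)cc(OCOC)c(OCOC)c1CC=C(C)C
F5 | step 10 | 5-hydroxy-3,7-bis(methoxymethoxy)-2-[3,4-bis(methoxymethoxy)-2,6-diprenylphenyl]-8-prenylchromen-4-one | CC(C)=CCc1c(OCOC)cc(O)c2c1oc(c(OCOC)c2=O)-c1c(CC=C(C)C)cc(OCOC)c(OCOC)c1CC=C(C)C
F6 | step 8 | racemic 7-(methoxymethoxy)-2-[4-(methoxymethoxy)-2-prenyl-3-(prenyloxy)phenyl]-5-(prenyloxy)chroman-4-one | O=C1CC(c2ccc(OCOC)c(OCC=C(C)C)c2CC=C(C)C)Oc2cc(OCOC)cc(OCC=C(C)C)c12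
F7 | step 8 | 7-(methoxymethoxy)-2-[4-(methoxymethoxy)-2-prenyl-3-(prenyloxy)phenyl]-5-(prenyloxy)chromen-4-one | O=c1cc(-c2ccc(OCOC)c(OCC=C(C)C)c2CC=C(C)C)oc2cc(OCOC)cc(OCC=C(C)C)c12
F8 | step 3 | 3-hydroxy-4-(methoxymethoxy)-2-(prop-2-en-1-yl)benzaldehyde | COCOc1ccc(C=O)c(CC=C)c1O
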